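## The problem

CNP0172554.1 (24) is a 5,7-dihydroxyflavone whose ring B is the benzo ring of a 2,3-dihydrobenzofuran. The chromone is attached through its C2 to C5 of the benzofuran, para to the ring oxygen O1, and a prenyl group sits at C7, ortho to O1 on the other side. The only stereocentres are the neighbouring C2 (bearing the 2-hydroxypropan-2-yl group) and C3 (a secondary benzylic carbinol), and they are 2S,3S, which places the two oxygenated substituents trans. Nothing else in the molecule is chiral, so the absolute sense must come from a reagent or an auxiliary. Once C3 is fixed, the five-membered ring lets it govern C2, because a carbonyl-bearing C2 can settle trans to the C3 oxygen. The C3 hydroxyl is benzylic and conjugated through C3a and C7a with O1; acid ionises it, and loss of water across C2–C3 gives an aromatic benzofuran and erases both centres. The prenyl alkene excludes hydrogenolysis, electrophilic oxidants and strong acid, and the γ-pyranone with its two phenols is sensitive to strong nucleophiles, so protecting groups have to come off with fluoride. The enabling feature is that C3 is bonded to C3a, the arene carbon ortho to the oxygen-bearing C7a. C3 is therefore the carbonyl carbon of a salicylaldehyde and C2 is the single carbon between that carbonyl and the phenol oxygen, so a one-carbon unit that is first nucleophilic and then electrophilic, a sulfonium ylide, can insert C2 and close the ring in one operation.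

## Retrosynthesis

The three silicon–oxygen bonds are cut first: 24 comes from the tris-silyl ether 23. Fluoride is the only deprotection that spares the benzylic carbinol, the prenyl alkene and the pyranone at once. This fixes silyl groups for the two chromone phenols and for the C3 oxygen.

Next the bond between C5 of the benzofuran and C2 of the chromone is cut, giving arylboronate 18 and 2-iodochromone 22. Building the pyranone on ring B from a carboxylic acid would end in an acid- or base-driven cyclodehydration that the C3 carbinol would not survive. The cross-coupling brings ring A and the pyranone in intact. It asks for a coupling mild enough to keep the silyl ethers and the tertiary alcohol.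

Iodide 22 is cut at the C2–I bond to the bis-silyl chromone 20, which comes from purchasable 5,7-dihydroxychromone 19. The C2–H, flanked by the ring oxygen, is the most acidic vinylic position, so metalation and iodination should install the halogen without building the ring.

Boronate 18 is traced to bromide 17 (C–B for C–Br), 17 to the silylated ester 15 by removal of the two methyl groups of the tertiary carbinol, and 15 to hydroxy ester 14. An ester at C2 is chosen because it stabilises the ylide in the key step, makes C2 epimerisable toward trans, and becomes the 2-hydroxypropan-2-yl group by twofold methyl addition. The silyl group goes on before the methyl addition so that no free aldolate is exposed to the organometallic. The bromide para to O1 is a spectator until it is needed.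

The key cut removes both bonds to C2 of 14, C2–C3 and O1–C2, giving salicylaldehyde 6 and sulfonium ylide 12. Cutting only O1–C7a, only C2–C3 or only O1–C2 would each leave a chiral open-chain precursor to be made separately. The double cut leaves a flat, achiral aldehyde and a one-carbon reagent and creates the ring and both stereocentres together. The forward reaction must form the C–C bond before the C–O bond, give the trans ring in one absolute sense, and stop short of dehydration.

Ylide 12 comes from sulfonium bromide 11, and 11 from trans-2,5-dimethylthiolane 9 and ethyl bromoacetate 10. Sulfide 9 is cut at both C–S bonds to bis-mesylate 8 and then to commercial enantiopure hexane-2,5-diol 7. The twofold symmetry of 9 means that sulfur does not become a stereocentre on alkylation, so only one salt and one ylide exist.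

Aldehyde 6 is cut at the aryl–CH2 bond of the prenyl group. A Claisen rearrangement of the 1,1-dimethylallyl ether 4 delivers the prenyl group only to the free position ortho to oxygen; direct C-prenylation would give O/C and regio-mixtures. Ether 4 comes by semihydrogenation of propargyl ether 3, and 3 from commercial 5-bromosalicylaldehyde 1 and 3-chloro-3-methylbut-1-yne 2.

## Roads not taken

Alternative 1: Ring B and the furan ring are dissolved together by cutting C3a–C7a, C4–C5 and C6–C7. The precursors are the 1,6-diyne A2, an ynol ether joined through O1, C2 and C3 to a terminal alkyne, and the 2-ethynylchromone A3. A metal-mediated (2+2+2) cyclotrimerisation, for instance with CpCo(CO)2 or RhCl(PPh3)3, would give A1, which is the same compound as 23.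
- Merits: this is the most convergent road. It closes two rings in one step, needs no 2-halochromone and no borylation, and in that respect it is better than the chosen plan.
- Weak points: A2 already holds both stereocentres, so a separate asymmetric synthesis of an acyclic propargylic 1,2-diol is still needed. The ynol ether of a hindered secondary alcohol is hard to prepare and hydrolytically fragile. The orientation of A3 (its substituted carbon must bond to C4, not C7) rests on sterics alone. A3 can trimerise with itself, and the prenyl alkene can enter as a 2π partner.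
- Comparison: the chosen plan makes the stereocentres and the furan ring in the same step from an achiral aldehyde, and the substitution pattern of ring B is fixed by the commercial arene 1.

Alternative 2: The furan ring is cut at O1–C7a. The secondary alkoxide of the fluoroarene A5, an anti diol side chain ortho to fluorine, would displace fluoride para to a methyl ester to give A4.
- Merits: the stereocentres are set in the open chain by reagent-controlled methods and no bond to them changes during ring closure. A4 has no epimerisable, dehydration-prone β-hydroxy ester. On stereochemical predictability this road is better than the chosen one.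
- Weak points: the fluoride is activated by one para ester only and is flanked by two ortho substituents, so strong base and heat are needed. Under those conditions the silyl group can migrate from the benzylic oxygen to the C2 oxygen, and the tertiary alkoxide can attack instead to give a six-membered chroman. Making the anti diol next to a prenyl alkene excludes the obvious dihydroxylation. The ester must then be turned into the flavone over several steps.
- Comparison: the chosen plan closes the ring under weak base at low temperature, has only one possible oxygen nucleophile, and reaches the flavone by one coupling.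

Alternative 3: Ring A is made last by cutting C5–C6, C7–C8 and C4a–C5. Irradiation of diazo ketone A7 would give a pyranonyl ketene by Wolff rearrangement. This would add to (triisopropylsiloxy)ethyne A8, and four-electron ring opening followed by six-electron electrocyclisation would give A6.
- Merits: the 5-hydroxyl and the 7-oxygen are differentiated from the start, the ring A pattern is regiospecific, and no aryl–chromone coupling is needed. In these respects it is better than the chosen plan.
- Weak points: A7 is reached only by a long linear sequence that carries the finished, sensitive dihydrobenzofuran through pyranone construction and diazo ketone formation. The 4-pyranone is itself photoactive. The ketene can be trapped by the free tertiary hydroxyl or by the prenyl alkene.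
- Comparison: the chosen plan buys ring A, is convergent, and keeps the stereodefined fragment away from diazo and photochemistry.

Key step: step 7

Assumption: the thiolanium ylide 12 is the enantiomer that delivers the 3S carbinol; either enantiomeric salt is available from the corresponding hexane-2,5-diol and nothing else in the route depends on the choice.

Step 1
Reactants: 1 5-bromo-2-hydroxybenzaldehyde (5-bromosalicylaldehyde); 2 3-chloro-3-methylbut-1-yne
Product: 3 5-bromo-2-[(2-methylbut-3-yn-2-yl)oxy]benzaldehyde
Conditions: 2 (1.5 equiv), DBU, CuCl2 (1 mol%), MeCN, 0 °C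
Reagents that add atoms: none
Why: Copper-catalysed propargylic etherification of a phenol: the tertiary propargylic chloride is ionised through a copper acetylide and captured by the phenoxide, which works for electron-poor, hydrogen-bonded phenols where carbonate-mediated alkylation is slow; no stereocentre is formed.

Step 2
Reactants: 3 5-bromo-2-[(2-methylbut-3-yn-2-yl)oxy]benzaldehyde
Product: 4 5-bromo-2-[(2-methylbut-3-en-2-yl)oxy]benzaldehyde
Conditions: H2 (1 atm), Pd/CaCO3 poisoned with Pb(OAc)2 (Lindlar catalyst), quinoline, EtOAc, rt
Reagents that add atoms: none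
Why: Lindlar semihydrogenation: the poisoned palladium surface reduces the terminal alkyne to the alkene and stops there, and it should neither hydrogenolyse the aryl bromide nor reduce the aldehyde.

Step 3
Reactants: 4 5-bromo-2-[(2-methylbut-3-en-2-yl)oxy]benzaldehyde
Product: 6 5-bromo-2-hydroxy-3-(3-methylbut-2-en-1-yl)benzaldehyde, via ortho-dienone 5 (not isolated)
Conditions: o-xylene, 140 °C, base-washed glassware
Reagents that add atoms: none
Why: Aromatic Claisen rearrangement: a chair [3,3] shift moves the 1,1-dimethylallyl group from oxygen to the only free ortho carbon with allylic transposition, so the reverse-prenyl ether becomes a normal prenyl group, and dienone 5 enolises to the phenol; the para position is blocked by bromine.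

Step 4
Reactants: 7 hexane-2,5-diol (one enantiomer)
Product: 8 hexane-2,5-diyl dimethanesulfonate
Conditions: MsCl (2.4 equiv), Et3N, CH2Cl2, 0 °C
Reagents that add atoms: methanesulfonyl chloride, CS(=O)(=O)Cl
Why: Mesylation of both secondary hydroxyls at oxygen; the C–O bonds and the two stereogenic carbons are untouched.

Step 5
Reactants: 8 hexane-2,5-diyl dimethanesulfonate
Product: 9 trans-2,5-dimethylthiolane
Conditions: Na2S·9H2O, DMSO, rt
Reagents that add atoms: sodium sulfide (used as the nonahydrate), [Na+].[Na+].[S-2]
Why: Twofold SN2 displacement by sulfide, the second a 5-exo-tet closure; each carbon is inverted once, so the enantiopure bis-mesylate gives the twofold-symmetric trans-thiolane.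

Step 6
Reactants: 9 trans-2,5-dimethylthiolane; 10 ethyl bromoacetate
Product: 11 trans-1-(2-ethoxy-2-oxoethyl)-2,5-dimethylthiolan-1-ium bromide
Conditions: acetone, rt, 48 h
Reagents that add atoms: none
Why: S-Alkylation of a dialkyl sulfide by an α-bromo ester (SN2 at the activated methylene); the two lone pairs of the twofold-symmetric sulfide are equivalent, so sulfur is not a stereocentre and a single salt forms.

Step 7
Reactants: 6 5-bromo-2-hydroxy-3-(3-methylbut-2-en-1-yl)benzaldehyde; 11 trans-1-(2-ethoxy-2-oxoethyl)-2,5-dimethylthiolan-1-ium bromide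
Product: 14 ethyl (2S,3S)-5-bromo-3-hydroxy-7-(3-methylbut-2-en-1-yl)-2,3-dihydro-1-benzofuran-2-carboxylate, via ylide 12 (not isolated), via betaine 13 (not isolated)
Conditions: 11 (1.2 equiv, its enantiomer chosen for the 3S product), Cs2CO3 (1.2 equiv), MeCN, 0 °C, 30 min; then 6, −20 → 0 °C
Reagents that add atoms: none
Why: Cs2CO3 converts salt 11 into the ester-stabilised ylide 12, whose carbon adds reversibly to the hydrogen-bond-activated aldehyde of 6 and forms the C2–C3 bond. After proton transfer from the phenol, zwitterion 13 holds phenoxide and sulfonium in a 1,5-relationship, and the phenoxide displaces the thiolane at C2 with inversion in a 5-exo-tet closure that forms O1–C2 and releases sulfide 9 for reuse. The closest known reaction type is the formal (4+1) annulation of salicylaldehydes, salicylimines and ortho-quinone methides with stabilised sulfonium ylides to trans-2-acyl-2,3-dihydrobenzofurans. C3 is set by the twofold-symmetric thiolanium group: it biases the aldehyde face taken in the reversible addition and, as the leaving group, the rate at which each diastereomeric betaine closes, so with the chosen enantiomer the 3S series should drain through (2R,3S)-13 (Curtin–Hammett control). C2 follows from the invertive displacement and from the preference for ester and hydroxyl on opposite faces of the five-membered ring, with the acidic C2–H allowing any cis ester to equilibrate to trans. The step needs C–C bond formation ahead of O-alkylation, no dehydration to the benzofuran and no retro-aldol cleavage; the ortho hydroxyl (first proton donor, then nucleophile), the single equivalent of weak base and the low temperature are meant to secure this, while the bromide and the prenyl group are inert.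

Step 8
Reactants: 14 ethyl (2S,3S)-5-bromo-3-hydroxy-7-(3-methylbut-2-en-1-yl)-2,3-dihydro-1-benzofuran-2-carboxylate
Product: 15 ethyl (2S,3S)-5-bromo-3-[(tert-butyldimethylsilyl)oxy]-7-(3-methylbut-2-en-1-yl)-2,3-dihydro-1-benzofuran-2-carboxylate
Conditions: TBSCl (1.5 equiv), imidazole, DMF, rt
Reagents that add atoms: tert-butyldimethylsilyl chloride, CC(C)(C)[Si](C)(C)Cl
Why: Silyl ether formation at the only hydroxyl; imidazole is too weak a base to enolise the ester, so C2 should not epimerise and no water is lost across C2–C3.

Step 9
Reactants: 15 ethyl (2S,3S)-5-bromo-3-[(tert-butyldimethylsilyl)oxy]-7-(3-methylbut-2-en-1-yl)-2,3-dihydro-1-benzofuran-2-carboxylate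
Product: 17 2-[(2S,3S)-5-bromo-3-[(tert-butyldimethylsilyl)oxy]-7-(3-methylbut-2-en-1-yl)-2,3-dihydro-1-benzofuran-2-yl]propan-2-ol, via methyl ketone 16 (not isolated)
Conditions: MeMgBr (3.5 equiv), THF, −40 → 0 °C; aq. NH4Cl
Reagents that add atoms: methylmagnesium bromide, C[Mg]Br
Why: Twofold Grignard addition to an ester through methyl ketone 16; the α-alkoxy ester and ketone are activated for addition, which should outrun enolisation at low temperature, and neither stereocentre takes part.

Step 10
Reactants: 17 2-[(2S,3S)-5-bromo-3-[(tert-butyldimethylsilyl)oxy]-7-(3-methylbut-2-en-1-yl)-2,3-dihydro-1-benzofuran-2-yl]propan-2-ol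
Product: 18 2-[(2S,3S)-3-[(tert-butyldimethylsilyl)oxy]-7-(3-methylbut-2-en-1-yl)-5-(4,4,5,5-tetramethyl-1,3,2-dioxaborolan-2-yl)-2,3-dihydro-1-benzofuran-2-yl]propan-2-ol
Conditions: B2pin2 (1.3 equiv), Pd(dppf)Cl2 (5 mol%), KOAc, 1,4-dioxane, 85 °C
Reagents that add atoms: bis(pinacolato)diboron, CC1(C)OB(OC1(C)C)B1OC(C)(C)C(C)(C)O1
Why: Miyaura borylation: oxidative addition of zerovalent palladium to the aryl bromide, acetate-assisted transmetalation with the diboron reagent and reductive elimination; the weak base KOAc tolerates the free tertiary alcohol, the silyl ether and the prenyl alkene.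

Step 11
Reactants: 19 5,7-dihydroxy-4H-chromen-4-one
Product: 20 5,7-bis[(tert-butyldimethylsilyl)oxy]-4H-chromen-4-one
Conditions: TBSOTf (2.6 equiv), 2,6-lutidine, CH2Cl2, 0 °C → rt
Reagents that add atoms: tert-butyldimethylsilyl trifluoromethanesulfonate, CC(C)(C)[Si](C)(C)OS(=O)(=O)C(F)(F)F
Why: O-Silylation of both phenols; the triflate is reactive enough for the 5-hydroxyl, which is hydrogen-bonded to the C4 carbonyl, and the hindered pyridine base does not add to the pyranone.

Step 12
Reactants: 20 5,7-bis[(tert-butyldimethylsilyl)oxy]-4H-chromen-4-one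
Product: 22 5,7-bis[(tert-butyldimethylsilyl)oxy]-2-iodo-4H-chromen-4-one, via 2-lithiochromone 21 (not isolated)
Conditions: lithium 2,2,6,6-tetramethylpiperidide (1.2 equiv), THF, −78 °C, 20 min; then I2, −78 °C
Reagents that add atoms: iodine, II
Why: Deprotonation of the chromone at C2, the vinylic C–H flanked by the ring oxygen, with a hindered lithium amide, then iodinolysis of the C–Li bond; low temperature and a short metalation time limit addition of 21 to unmetalated 20.

Step 13
Reactants: 18 2-[(2S,3S)-3-[(tert-butyldimethylsilyl)oxy]-7-(3-methylbut-2-en-1-yl)-5-(4,4,5,5-tetramethyl-1,3,2-dioxaborolan-2-yl)-2,3-dihydro-1-benzofuran-2-yl]propan-2-ol; 22 5,7-bis[(tert-butyldimethylsilyl)oxy]-2-iodo-4H-chromen-4-one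
Product: 23 5,7-bis[(tert-butyldimethylsilyl)oxy]-2-[(2S,3S)-3-[(tert-butyldimethylsilyl)oxy]-2-(2-hydroxypropan-2-yl)-7-(3-methylbut-2-en-1-yl)-2,3-dihydro-1-benzofuran-5-yl]-4H-chromen-4-one
Conditions: Pd(dppf)Cl2 (5 mol%), K3PO4 (2 equiv), 1,4-dioxane/H2O (10:1), 60 °C
Reagents that add atoms: none
Why: Suzuki–Miyaura coupling: the 2-iodochromone is a vinylogous acyl iodide that adds readily to zerovalent palladium, so a mild phosphate base and 60 °C should suffice; no stereocentre is touched and the benzylic oxygen stays silylated.

Step 14
Reactants: 23 5,7-bis[(tert-butyldimethylsilyl)oxy]-2-[(2S,3S)-3-[(tert-butyldimethylsilyl)oxy]-2-(2-hydroxypropan-2-yl)-7-(3-methylbut-2-en-1-yl)-2,3-dihydro-1-benzofuran-5-yl]-4H-chromen-4-one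
Product: 24 5,7-dihydroxy-2-[(2S,3S)-3-hydroxy-2-(2-hydroxypropan-2-yl)-7-(3-methylbut-2-en-1-yl)-2,3-dihydro-1-benzofuran-5-yl]-4H-chromen-4-one
Conditions: TBAF (4 equiv), AcOH (4 equiv), THF, 0 °C → rt
Reagents that add atoms: none
Why: Fluoride-induced cleavage of the two aryl silyl ethers and the secondary silyl ether; acetic acid buffers the fluoride, so the benzylic carbinol is not ionised by acid and the pyranone is not opened by free alkoxide.

## Compound list

1 | 5-bromo-2-hydroxybenzaldehyde | O=Cc1cc(Br)ccc1O | starting material
2 | 3-chloro-3-methylbut-1-yne | CC(C)(Cl)C#C | starting material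
3 | 5-bromo-2-[(2-methylbut-3-yn-2-yl)oxy]benzaldehyde | O=Cc1cc(Br)ccc1OC(C)(C)C#C | intermediate
4 | 5-bromo-2-[(2-methylbut-3-en-2-yl)oxy]benzaldehyde | O=Cc1cc(Br)ccc1OC(C)(C)C=C | intermediate
5 | 4-bromo-2-formyl-6-(3-methylbut-2-en-1-yl)cyclohexa-2,4-dien-1-one (ortho-dienone, not isolated, racemic at C6) | O=CC1=CC(Br)=CC(CC=C(C)C)C1=O | intermediate
6 | 5-bromo-2-hydroxy-3-(3-methylbut-2-en-1-yl)benzaldehyde | CC(C)=CCc1cc(Br)cc(C=O)c1O | intermediate
7 | hexane-2,5-diol (one enantiomer; its stereocentres left unspecified in the SMILES of 7–9 and 11–13) | CC(O)CCC(C)O | starting material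
8 | hexane-2,5-diyl dimethanesulfonate (one enantiomer) | CC(OS(C)(=O)=O)CCC(C)OS(C)(=O)=O | intermediate
9 | trans-2,5-dimethylthiolane | S1C(C)CCC1C | intermediate
10 | ethyl bromoacetate | CCOC(=O)CBr | starting material
11 | trans-1-(2-ethoxy-2-oxoethyl)-2,5-dimethylthiolan-1-ium bromide | [Br-].CCOC(=O)C[S+]1C(C)CCC1C | intermediate
12 | (trans-2,5-dimethylthiolan-1-ium-1-yl)(ethoxycarbonyl)methanide (ylide, not isolated) | CCOC(=O)[CH-][S+]1C(C)CCC1C | intermediate
13 | ethyl (2R,3S)-3-[5-bromo-3-(3-methylbut-2-en-1-yl)-2-oxidophenyl]-2-(trans-2,5-dimethylthiolan-1-ium-1-yl)-3-hydroxypropanoate (betaine, not isolated) | CC(C)=CCc1cc(Br)cc(c1[O-])[C@H](O)[C@H](C(=O)OCC)[S+]2C(C)CCC2C | intermediate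
14 | ethyl (2S,3S)-5-bromo-3-hydroxy-7-(3-methylbut-2-en-1-yl)-2,3-dihydro-1-benzofuran-2-carboxylate | CC(C)=CCc1cc(Br)cc2c1O[C@H](C(=O)OCC)[C@H]2O | intermediate
15 | ethyl (2S,3S)-5-bromo-3-[(tert-butyldimethylsilyl)oxy]-7-(3-methylbut-2-en-1-yl)-2,3-dihydro-1-benzofuran-2-carboxylate | CC(C)=CCc1cc(Br)cc2c1O[C@H](C(=O)OCC)[C@H]2O[Si](C)(C)C(C)(C)C | intermediate
16 | 1-[(2S,3S)-5-bromo-3-[(tert-butyldimethylsilyl)oxy]-7-(3-methylbut-2-en-1-yl)-2,3-dihydro-1-benzofuran-2-yl]ethan-1-one (methyl ketone, not isolated) | CC(C)=CCc1cc(Br)cc2c1O[C@H](C(C)=O)[C@H]2O[Si](C)(C)C(C)(C)C | intermediate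
17 | 2-[(2S,3S)-5-bromo-3-[(tert-butyldimethylsilyl)oxy]-7-(3-methylbut-2-en-1-yl)-2,3-dihydro-1-benzofuran-2-yl]propan-2-ol | CC(C)=CCc1cc(Br)cc2c1O[C@H](C(C)(C)O)[C@H]2O[Si](C)(C)C(C)(C)C | intermediate
18 | 2-[(2S,3S)-3-[(tert-butyldimethylsilyl)oxy]-7-(3-methylbut-2-en-1-yl)-5-(4,4,5,5-tetramethyl-1,3,2-dioxaborolan-2-yl)-2,3-dihydro-1-benzofuran-2-yl]propan-2-ol | CC(C)=CCc1cc(B3OC(C)(C)C(C)(C)O3)cc2c1O[C@H](C(C)(C)O)[C@H]2O[Si](C)(C)C(C)(C)C | intermediate
19 | 5,7-dihydroxy-4H-chromen-4-one | O=c1ccoc2cc(O)cc(O)c12 | starting material
20 | 5,7-bis[(tert-butyldimethylsilyl)oxy]-4H-chromen-4-one | O=c1ccoc2cc(O[Si](C)(C)C(C)(C)C)cc(O[Si](C)(C)C(C)(C)C)c12 | intermediate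
21 | {5,7-bis[(tert-butyldimethylsilyl)oxy]-4-oxo-4H-chromen-2-yl}lithium (not isolated) | O=c1cc([Li])oc2cc(O[Si](C)(C)C(C)(C)C)cc(O[Si](C)(C)C(C)(C)C)c12 | intermediate
22 | 5,7-bis[(tert-butyldimethylsilyl)oxy]-2-iodo-4H-chromen-4-one | O=c1cc(I)oc2cc(O[Si](C)(C)C(C)(C)C)cc(O[Si](C)(C)C(C)(C)C)c12 | intermediate
23 | 5,7-bis[(tert-butyldimethylsilyl)oxy]-2-[(2S,3S)-3-[(tert-butyldimethylsilyl)oxy]-2-(2-hydroxypropan-2-yl)-7-(3-methylbut-2-en-1-yl)-2,3-dihydro-1-benzofuran-5-yl]-4H-chromen-4-one | CC(C)=CCc1cc(-c2cc(=O)c3c(O[Si](C)(C)C(C)(C)C)cc(O[Si](C)(C)C(C)(C)C)cc3o2)cc2c1O[C@H](C(C)(C)O)[C@H]2O[Si](C)(C)C(C)(C)C | intermediate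
24 | 5,7-dihydroxy-2-[(2S,3S)-3-hydroxy-2-(2-hydroxypropan-2-yl)-7-(3-methylbut-2-en-1-yl)-2,3-dihydro-1-benzofuran-5-yl]-4H-chromen-4-one | CC(C)=CCc1cc(-c2cc(=O)c3c(O)cc(O)cc3o2)cc2c1O[C@H](C(C)(C)O)[C@H]2O | target

## Step count and least certain steps

Total: 14 steps. Longest linear sequence: 9 steps (steps 1, 2, 3, 7, 8, 9, 10, 13, 14 from 5-bromosalicylaldehyde 1). The sulfonium salt (steps 4–6) and the iodochromone (steps 11–12) are side branches.

Step 7 (key step). The likeliest failure is insufficient discrimination between the two aldehyde faces: the stabilised ylide adds reversibly, and the stereogenic carbons of the thiolane sit two bonds from the reacting carbon. Two further risks are alkylation of the phenoxide by salt 11 before any C–C bond forms, followed by an unselective aldol closure, and base-induced loss of water toward the benzofuran. The fallback gives up the ylide and reagent control for a covalent auxiliary and an intramolecular aldol reaction. It sets out from aldehyde 6 and rejoins the route at 17.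
- Aldehyde 6 is O-alkylated (K2CO3, acetone) with (1R,2S,5R)-menthyl bromoacetate F1, prepared from (−)-menthol and bromoacetyl bromide, to give (1R,2S,5R)-menthyl [4-bromo-2-formyl-6-(3-methylbut-2-en-1-yl)phenoxy]acetate F2.
- Enolisation with LiHMDS at −78 °C should close the ring by a 5-exo-trig aldol addition. The two trans products are diastereomers because of the menthyl group and would be separated by crystallisation or chromatography to give (1R,2S,5R)-menthyl (2S,3S)-5-bromo-3-hydroxy-7-(3-methylbut-2-en-1-yl)-2,3-dihydro-1-benzofuran-2-carboxylate F3.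
- Silylation as in step 8 gives the silyl ether F4, and MeMgBr as in step 9 converts F4 into 17 with release of menthol.

Step 12. The likeliest failure is conjugate addition of the lithiated chromone, or of the amide base, to C2 of chromone that has not yet been metalated; metalation ortho to a silyloxy group and silyl migration are lesser risks. The fallback builds the halogen in during ring construction instead of metalating a finished chromone. It sets out from boronate 18, which is kept, and rejoins at 23.
- Phloroglucinol is C-acylated with 3,3-dichloroacryloyl chloride (AlCl3) to 3,3-dichloro-1-(2,4,6-trihydroxyphenyl)prop-2-en-1-one F5.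
- F5 closes by intramolecular vinylic substitution (NaOAc, EtOH) to 2-chloro-5,7-dihydroxy-4H-chromen-4-one F6.
- Silylation as in step 11 gives 2-chloro-5,7-bis[(tert-butyldimethylsilyl)oxy]-4H-chromen-4-one F7, which is coupled with 18 under the conditions of step 13, with SPhos as ligand for the chloride, to give 23.

Step 13. The likeliest failures are protodeboronation of the electron-rich boronate, hydroxide addition–elimination at C2 of the iodochromone, and early loss of an aryl silyl group to a phenoxide that slows oxidative addition. Partial loss of aryl silyl groups in the product is harmless, since step 14 removes them all. The fallback reverses the polarity and works without base or water. It sets out from bromide 17, skipping step 10, and rejoins at 23. Lithiochromone 21 is transmetalated with ZnCl2 to chloro{5,7-bis[(tert-butyldimethylsilyl)oxy]-4-oxo-4H-chromen-2-yl}zinc F8. A Negishi coupling with 17 (Pd(OAc)2, SPhos, THF, 50 °C; a second equivalent of F8 is allowed for the free tertiary hydroxyl) should give 23.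

Step 9. The likeliest failure is enolisation of ester 15 or ketone 16 by the Grignard reagent with expulsion of silanolate from C3, which would aromatise the ring; a stalled second addition is a lesser risk. The fallback carries no protecting group through the addition. It sets out from 14 and rejoins at 17. Excess MeMgBr first turns the C3 hydroxyl of 14 into a magnesium alkoxide, which cannot leave and lowers the acidity of C2–H, and then adds twice to give (2S,3S)-5-bromo-2-(2-hydroxypropan-2-yl)-7-(3-methylbut-2-en-1-yl)-2,3-dihydro-1-benzofuran-3-ol F9. Selective silylation of the secondary hydroxyl (TBSCl, imidazole, DMF) gives 17.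

## Further compounds

F1 | step 7 | (1R,2S,5R)-2-isopropyl-5-methylcyclohexyl bromoacetate ((−)-menthyl bromoacetate) | CC(C)[C@@H]1CC[C@@H](C)C[C@H]1OC(=O)CBr
F2 | step 7 | (1R,2S,5R)-menthyl [4-bromo-2-formyl-6-(3-methylbut-2-en-1-yl)phenoxy]acetate | CC(C)[C@@H]1CC[C@@H](C)C[C@H]1OC(=O)COc1c(CC=C(C)C)cc(Br)cc1C=O
F3 | step 7 | (1R,2S,5R)-menthyl (2S,3S)-5-bromo-3-hydroxy-7-(3-methylbut-2-en-1-yl)-2,3-dihydro-1-benzofuran-2-carboxylate | CC(C)=CCc1cc(Br)cc2c1O[C@H](C(=O)O[C@@H]3C[C@H](C)CC[C@H]3C(C)C)[C@H]2O
F4 | step 7 | (1R,2S,5R)-menthyl (2S,3S)-5-bromo-3-[(tert-butyldimethylsilyl)oxy]-7-(3-methylbut-2-en-1-yl)-2,3-dihydro-1-benzofuran-2-carboxylate | CC(C)=CCc1cc(Br)cc2c1O[C@H](C(=O)O[C@@H]3C[C@H](C)CC[C@H]3C(C)C)[C@H]2O[Si](C)(C)C(C)(C)C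
F5 | step 12 | 3,3-dichloro-1-(2,4,6-trihydroxyphenyl)prop-2-en-1-one | O=C(C=C(Cl)Cl)c1c(O)cc(O)cc1O
F6 | step 12 | 2-chloro-5,7-dihydroxy-4H-chromen-4-one | O=c1cc(Cl)oc2cc(O)cc(O)c12
F7 | step 12 | 2-chloro-5,7-bis[(tert-butyldimethylsilyl)oxy]-4H-chromen-4-one | O=c1cc(Cl)oc2cc(O[Si](C)(C)C(C)(C)C)cc(O[Si](C)(C)C(C)(C)C)c12
F8 | step 13 | chloro{5,7-bis[(tert-butyldimethylsilyl)oxy]-4-oxo-4H-chromen-2-yl}zinc | O=c1cc([Zn]Cl)oc2cc(O[Si](C)(C)C(C)(C)C)cc(O[Si](C)(C)C(C)(C)C)c12
F9 | step 9 | (2S,3S)-5-bromo-2-(2-hydroxypropan-2-yl)-7-(3-methylbut-2-en-1-yl)-2,3-dihydro-1-benzofuran-3-ol | CC(C)=CCc1cc(Br)cc2c1O[C@H](C(C)(C)O)[C@H]2O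
A1 | alternative 1 | 5,7-bis[(tert-butyldimethylsilyl)oxy]-2-[(2S,3S)-3-[(tert-butyldimethylsilyl)oxy]-2-(2-hydroxypropan-2-yl)-7-(3-methylbut-2-en-1-yl)-2,3-dihydro-1-benzofuran-5-yl]-4H-chromen-4-one (identical with 23) | CC(C)=CCc1cc(-c2cc(=O)c3c(O[Si](C)(C)C(C)(C)C)cc(O[Si](C)(C)C(C)(C)C)cc3o2)cc2c1O[C@H](C(C)(C)O)[C@H]2O[Si](C)(C)C(C)(C)C
A2 | alternative 1 | (3S,4S)-4-[(tert-butyldimethylsilyl)oxy]-2-methyl-3-[(5-methylhex-4-en-1-yn-1-yl)oxy]hex-5-yn-2-ol | CC(C)=CCC#CO[C@H](C(C)(C)O)[C@@H](O[Si](C)(C)C(C)(C)C)C#C
A3 | alternative 1 | 5,7-bis[(tert-butyldimethylsilyl)oxy]-2-ethynyl-4H-chromen-4-one | C#Cc1cc(=O)c2c(O[Si](C)(C)C(C)(C)C)cc(O[Si](C)(C)C(C)(C)C)cc2o1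
A4 | alternative 2 | methyl (2S,3S)-3-[(tert-butyldimethylsilyl)oxy]-2-(2-hydroxypropan-2-yl)-7-(3-methylbut-2-en-1-yl)-2,3-dihydro-1-benzofuran-5-carboxylate | CC(C)=CCc1cc(C(=O)OC)cc2c1O[C@H](C(C)(C)O)[C@H]2O[Si](C)(C)C(C)(C)C
A5 | alternative 2 | methyl 3-[(1S,2S)-1-[(tert-butyldimethylsilyl)oxy]-2,3-dihydroxy-3-methylbutyl]-4-fluoro-5-(3-methylbut-2-en-1-yl)benzoate | CC(C)=CCc1cc(C(=O)OC)cc(c1F)[C@H](O[Si](C)(C)C(C)(C)C)[C@H](O)C(C)(C)O
A6 | alternative 3 | 2-[(2S,3S)-3-[(tert-butyldimethylsilyl)oxy]-2-(2-hydroxypropan-2-yl)-7-(3-methylbut-2-en-1-yl)-2,3-dihydro-1-benzofuran-5-yl]-5-hydroxy-7-[(triisopropylsilyl)oxy]-4H-chromen-4-one | CC(C)=CCc1cc(-c2cc(=O)c3c(O)cc(O[Si](C(C)C)(C(C)C)C(C)C)cc3o2)cc2c1O[C@H](C(C)(C)O)[C@H]2O[Si](C)(C)C(C)(C)C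
A7 | alternative 3 | 2-(2-diazoacetyl)-6-[(2S,3S)-3-[(tert-butyldimethylsilyl)oxy]-2-(2-hydroxypropan-2-yl)-7-(3-methylbut-2-en-1-yl)-2,3-dihydro-1-benzofuran-5-yl]-4H-pyran-4-one | CC(C)=CCc1cc(-c2cc(=O)cc(C(=O)C=[N+]=[N-])o2)cc2c1O[C@H](C(C)(C)O)[C@H]2O[Si](C)(C)C(C)(C)C
A8 | alternative 3 | (ethynyloxy)triisopropylsilane | C#CO[Si](C(C)C)(C(C)C)C(C)C
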